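**Retrosynthetic overview**

1. Target ⇐ Lindlar semi-hydrogenation of both alkynes ⇐ C7 O-acetylation of a diyne aldol.
2. Diyne aldol (C7–C8 bond) ⇐ dianion of (S)-2-chloro-4-hydroxy-4-(oct-2-ynyl)cyclopent-2-enone + methyl 7-oxohept-5-ynoate; C7 and C8 by substrate control.
3. Chloro-enone ⇐ α-chlorination ⇐ (S)-4-hydroxy-4-(oct-2-ynyl)cyclopent-2-enone ⇐ key C–O bond: catalytic enantioselective desymmetrizing allylic oxygenation of achiral 1-(oct-2-ynyl)cyclopent-3-en-1-ol (sets C12).
4. Achiral cyclopentenol ⇐ heptynide opening of a spiro-epoxide ⇐ ring-closing metathesis ⇐ ethyl chloroacetate + two equivalents of allylmagnesium bromide.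
5. Ring order: the only ring (cyclopentene) is closed first by metathesis and is oxidized and substituted afterwards; no other ring is formed.

In step 4, whichever antipode of the diselenide catalyst gives the (S)-hydroxy-enone in a test run is used.

Prostaglandin numbering is used in the comments: C7 is the acetoxy carbon, C8 the ring CH, C12 the ring carbinol.

**Step 1**
Reactants: 1 ethyl chloroacetate; 2 allylmagnesium bromide
Product: 4 4-(chloromethyl)hepta-1,6-dien-4-ol, via chloromethyl ketone 3 (not isolated)
Conditions: 2 (1.0 M in Et2O, 2.3 equiv), THF, −78 → 0 °C; aq. NH4Cl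
Reagents that add atoms: allylmagnesium bromide (second equivalent of 2), C=CC[Mg]Br
Why: Double Grignard addition to an ester, in which the first equivalent of 2 displaces ethoxide to give 1-chloropent-4-en-2-one 3 and the second equivalent adds at once to this more electrophilic ketone, while the magnesium alkoxide of the tertiary chlorohydrin does not close to the epoxide below 0 °C; no stereocentre is formed.

**Step 2**
Reactants: 4 4-(chloromethyl)hepta-1,6-dien-4-ol
Product: 5 1-(chloromethyl)cyclopent-3-en-1-ol
Conditions: second-generation Grubbs catalyst RuCl2(=CHPh)(PCy3)(SIMes) (1 mol%), CH2Cl2 (0.1 M), 40 °C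
Reagents that add atoms: none
Why: Ring-closing metathesis of a 1,6-diene with a quaternary carbinol centre (gem-disubstituent effect) closes the cyclopentene with loss of ethene; the product is achiral.

**Step 3**
Reactants: 5 1-(chloromethyl)cyclopent-3-en-1-ol; 6 hept-1-yne
Product: 9 1-(oct-2-yn-1-yl)cyclopent-3-en-1-ol, via lithium heptynide 7 (not isolated), via spiro-epoxide 8 (not isolated)
Conditions: 6 (2.6 equiv), n-BuLi (2.5 equiv), THF, −78 → 0 °C; then 5, 0 °C → rt; DMPU, 45 °C; aq. NH4Cl
Reagents that add atoms: none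
Why: Intramolecular Williamson closure of the lithium alkoxide gives the spiro-epoxide, which the lithium acetylide opens by SN2 attack at the unhindered CH2 (the acetylide is too weak a base to isomerize the epoxide); the product is achiral and mirror-symmetric.

**Step 4**
Reactants: 9 1-(oct-2-yn-1-yl)cyclopent-3-en-1-ol
Product: 11 (S)-4-hydroxy-4-(oct-2-yn-1-yl)cyclopent-2-en-1-one, via allylic trans-diol 10 (not isolated)
Conditions: bis[2,6-bis(1-methoxyethyl)phenyl] diselenide (10 mol%; all four stereocentres alike, the antipode that furnishes 11), 2,4,6-tris(4-methoxyphenyl)pyrylium tetrafluoroborate (5 mol%), air, 465 nm LEDs, MeCN/H2O 10:1, 5 °C; then evaporate MeCN, MnO2 (15 equiv), CH2Cl2, rt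
Reagents that add atoms: water, O
Why: Proposed new method: enantioselective desymmetrizing selenium-π-acid allylic hydroxylation, in which photo-oxidation of the chiral diselenide (O2 as terminal oxidant, ending as water) gives an ArSe+ equivalent that forms a seleniranium ion on the strained ring alkene (faster than on the dialkyl alkyne) on the face syn to the tertiary OH, the C2-symmetric 1-methoxyethyl arms (Se···O contact) leave only one of the two enantiotopic ring carbons open to anti attack by water so that this C–O bond fixes the carbinol centre as S, oxidative elimination of selenium toward the CH2 remote from the new oxygen gives the transposed allylic diol and returns the catalyst, and MnO2 then oxidizes only the secondary allylic alcohol; the closest known reaction types are photo-aerobic selenium-π-acid allylic acyloxylation of simple alkenes and asymmetric oxyselenenylation–elimination with chiral diselenides.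

**Step 5**
Reactants: 11 (S)-4-hydroxy-4-(oct-2-yn-1-yl)cyclopent-2-en-1-one
Product: 12 (S)-2-chloro-4-hydroxy-4-(oct-2-yn-1-yl)cyclopent-2-en-1-one
Conditions: PhICl2 (1.2 equiv), pyridine (3 equiv), CH2Cl2, 0 °C → rt, dark
Reagents that add atoms: (dichloroiodo)benzene, ClI(Cl)c1ccccc1
Why: α-Chlorination of an enone by addition–elimination (chlorine is delivered across the electron-poor ring C=C and pyridine then removes the acidic α-hydrogen with loss of the β-chloride), with the tertiary alcohol and, in the dark at 0 °C, the dialkyl alkyne as spectators; the stereocentre is not touched.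

**Step 6**
Reactants: 13 methyl hex-5-ynoate
Product: 15 methyl 7-oxohept-5-ynoate, via lithium acetylide 14 (not isolated)
Conditions: LiN(i-Pr)2 (1.05 equiv), THF, −78 °C; DMF (2 equiv), −78 → −20 °C; inverse quench into cold 10% aq. KH2PO4
Reagents that add atoms: N,N-dimethylformamide, CN(C)C=O
Why: Formylation of a lithium acetylide with DMF works because the sp C–H is the most acidic and the fastest-removed proton in THF at −78 °C, and the hemiaminal alkoxide survives until the buffered inverse quench, which keeps dimethylamine from adding to the ynal.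

**Step 7**
Reactants: 12 (S)-2-chloro-4-hydroxy-4-(oct-2-yn-1-yl)cyclopent-2-en-1-one; 15 methyl 7-oxohept-5-ynoate
Product: 17 methyl (7R)-7-[(1R,2S)-4-chloro-2-hydroxy-2-(oct-2-yn-1-yl)-5-oxocyclopent-3-en-1-yl]-7-hydroxyhept-5-ynoate, via dilithium dianion 16 (not isolated)
Conditions: 12 added to LiN(i-Pr)2 (2.3 equiv), THF, −78 °C, 30 min; 15 (1.3 equiv), −78 °C, 15 min; aq. NH4Cl at −78 °C
Reagents that add atoms: none
Why: Aldol addition of a β-alkoxide ketone dianion (Fráter–Seebach type), in which the ring-locked E-enolate reacts through a Zimmerman–Traxler chair to give the anti aldol and the ynal is delivered to the face syn to the small lithium alkoxide and anti to the propargylic chain, setting C8 as R (side chain cis to OH) and C7 in the arrangement that is 7R here and 7S in the target (priority change alkyne → alkene); the alkoxide cannot leave, so no β-elimination occurs.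

**Step 8**
Reactants: 17 methyl (7R)-7-[(1R,2S)-4-chloro-2-hydroxy-2-(oct-2-yn-1-yl)-5-oxocyclopent-3-en-1-yl]-7-hydroxyhept-5-ynoate
Product: 18 methyl (7R)-7-(acetyloxy)-7-[(1R,2S)-4-chloro-2-hydroxy-2-(oct-2-yn-1-yl)-5-oxocyclopent-3-en-1-yl]hept-5-ynoate
Conditions: Ac2O (1.5 equiv), pyridine, CH2Cl2, 0 °C
Reagents that add atoms: acetic anhydride, CC(=O)OC(C)=O
Why: O-Acetylation takes the secondary propargylic hydroxyl only (the tertiary one does not react without DMAP), and low temperature without strong base avoids β-elimination of acetate; no stereocentre changes.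

**Step 9**
Reactants: 18 methyl (7R)-7-(acetyloxy)-7-[(1R,2S)-4-chloro-2-hydroxy-2-(oct-2-yn-1-yl)-5-oxocyclopent-3-en-1-yl]hept-5-ynoate
Product: 19 punaglandin 8, methyl (5Z,7S)-7-(acetyloxy)-7-{(1R,2S)-4-chloro-2-hydroxy-2-[(2Z)-oct-2-en-1-yl]-5-oxocyclopent-3-en-1-yl}hept-5-enoate
Conditions: H2 (1 atm, stopped at 2.0 equiv uptake), Lindlar catalyst (5% Pd on CaCO3, poisoned with Pb(OAc)2), quinoline (0.5 equiv), EtOAc, 0 °C → rt
Reagents that add atoms: none
Why: Lindlar semi-hydrogenation delivers H2 syn to both internal alkynes to give the two Z-alkenes, while the trisubstituted chloro-enone, the vinylic C–Cl, the acetate and the ester are not reduced on the quinoline-poisoned surface; no stereocentre is touched.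

**Compound list**

1 | ethyl chloroacetate | CCOC(=O)CCl | starting material
2 | allylmagnesium bromide | C=CC[Mg]Br | starting material
3 | 1-chloropent-4-en-2-one | ClCC(=O)CC=C | intermediate (not isolated)
4 | 4-(chloromethyl)hepta-1,6-dien-4-ol | C=CCC(O)(CCl)CC=C | intermediate
5 | 1-(chloromethyl)cyclopent-3-en-1-ol | OC1(CCl)CC=CC1 | intermediate
6 | hept-1-yne | C#CCCCCC | starting material
7 | lithium hept-1-yn-1-ide | [Li+].[C-]#CCCCCC | intermediate (not isolated)
8 | 1-oxaspiro[2.4]hept-5-ene | C1=CCC2(C1)CO2 | intermediate (not isolated)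
9 | 1-(oct-2-yn-1-yl)cyclopent-3-en-1-ol (achiral) | CCCCCC#CCC1(O)CC=CC1 | intermediate
10 | (1S,4S)-1-(oct-2-yn-1-yl)cyclopent-2-ene-1,4-diol (hydroxyls trans) | CCCCCC#CC[C@@]1(O)C=C[C@@H](O)C1 | intermediate (not isolated)
11 | (S)-4-hydroxy-4-(oct-2-yn-1-yl)cyclopent-2-en-1-one | CCCCCC#CC[C@@]1(O)C=CC(=O)C1 | intermediate
12 | (S)-2-chloro-4-hydroxy-4-(oct-2-yn-1-yl)cyclopent-2-en-1-one | CCCCCC#CC[C@@]1(O)C=C(Cl)C(=O)C1 | intermediate
13 | methyl hex-5-ynoate | C#CCCCC(=O)OC | starting material
14 | methyl 6-lithiohex-5-ynoate | [Li+].[C-]#CCCCC(=O)OC | intermediate (not isolated)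
15 | methyl 7-oxohept-5-ynoate | O=CC#CCCCC(=O)OC | intermediate
16 | dilithium (S)-2-chloro-4-oxido-4-(oct-2-yn-1-yl)cyclopenta-1,5-dien-1-olate (alkoxide-enolate of 12) | CCCCCC#CC[C@@]1([O-])C=C(Cl)C([O-])=C1.[Li+].[Li+] | intermediate (not isolated)
17 | methyl (7R)-7-[(1R,2S)-4-chloro-2-hydroxy-2-(oct-2-yn-1-yl)-5-oxocyclopent-3-en-1-yl]-7-hydroxyhept-5-ynoate | CCCCCC#CC[C@@]1(O)C=C(Cl)C(=O)[C@@H]1[C@H](C#CCCCC(=O)OC)O | intermediate
18 | methyl (7R)-7-(acetyloxy)-7-[(1R,2S)-4-chloro-2-hydroxy-2-(oct-2-yn-1-yl)-5-oxocyclopent-3-en-1-yl]hept-5-ynoate | CCCCCC#CC[C@@]1(O)C=C(Cl)C(=O)[C@@H]1[C@H](C#CCCCC(=O)OC)OC(C)=O | intermediate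
19 | punaglandin 8, methyl (5Z,7S)-7-(acetyloxy)-7-{(1R,2S)-4-chloro-2-hydroxy-2-[(2Z)-oct-2-en-1-yl]-5-oxocyclopent-3-en-1-yl}hept-5-enoate | CCCCC/C=C\C[C@@]1(O)C=C(Cl)C(=O)[C@@H]1[C@H](/C=C\CCCC(=O)OC)OC(C)=O | target

**Count and risks**

Total steps: 9. Longest linear sequence: 8 (steps 1–5, 7–9); step 6 is a one-step side branch.

Three steps most likely to fail:

Step 4 (the proposed new method). Desymmetrizing a cis-cycloalkene through a seleniranium ion is the hardest case for chiral selenium electrophiles, so the ee may be low. Racemic background oxidation and selenium-induced cyclization of the homopropargylic alcohol are further risks. Fallback with known chemistry, setting out from 9 and returning at 11: hydroxyl-directed epoxidation (mCPBA, NaHCO3, CH2Cl2, 0 °C) gives meso-3-(oct-2-yn-1-yl)-6-oxabicyclo[3.1.0]hexan-3-ol F1. Enantioselective rearrangement of this meso epoxide to the allylic alcohol follows, using a chiral lithium amide: catalytic lithium amide of (1S,3R,4R)-3-(pyrrolidin-1-ylmethyl)-2-azabicyclo[2.2.1]heptane or its enantiomer, LiN(i-Pr)2, DBU, THF, 0 °C. This is an established desymmetrization of 4-substituted cyclopentene oxides and gives (1S,4R)-1-(oct-2-yn-1-yl)cyclopent-2-ene-1,4-diol F2. MnO2 in CH2Cl2 then gives 11. Here the stereocentre is set by enantiotopic proton removal.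

Step 5 (α-chlorination). The electrophilic chlorine source may also attack the side-chain alkyne. Fallback, setting out from 11 and returning at 12: nucleophilic epoxidation, which touches only the enone (30% H2O2, cat. NaOH, MeOH, −20 → 0 °C), gives (4S)-4-hydroxy-4-(oct-2-yn-1-yl)-6-oxabicyclo[3.1.0]hexan-2-one F3. Concentrated HCl in THF (0 °C → rt) then opens the epoxide at the α-carbon, and the β-hydroxy ketone dehydrates to give 12.

Step 7 (dianion aldol). Risks are retro-aldol opening or poor behaviour of the dianion, a low anti:syn ratio with the small alkynyl aldehyde, and imperfect facial control. Fallback, setting out from 12 and returning at 17: silylation (TMSCl, imidazole, DMF, 0 °C) gives (S)-2-chloro-4-(oct-2-yn-1-yl)-4-[(trimethylsilyl)oxy]cyclopent-2-en-1-one F4. Mono-enolization (LiN(i-Pr)2, 1.1 equiv, THF, −78 °C) gives lithium (S)-2-chloro-4-(oct-2-yn-1-yl)-4-[(trimethylsilyl)oxy]cyclopenta-1,5-dien-1-olate F5, a type of enolate with precedent in earlier punaglandin work. Addition of 15 gives methyl (7R)-7-[(1R,2S)-4-chloro-2-(oct-2-yn-1-yl)-5-oxo-2-[(trimethylsilyl)oxy]cyclopent-3-en-1-yl]-7-hydroxyhept-5-ynoate F6. If the anti:syn ratio is still poor, F4 can instead be enolized with chlorodicyclohexylborane/Et3N, which is reliably anti. AcOH/THF/H2O at rt then removes the silyl group to give 17. The trade-off is that facial selectivity with the silyl ether rests on sterics alone, so C8 epimers may need separation at F6.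

**Further compounds**

F1 | step 4 | meso-3-(oct-2-yn-1-yl)-6-oxabicyclo[3.1.0]hexan-3-ol (epoxide oxygen cis to the hydroxyl) | CCCCCC#CC[C@]1(O)C[C@H]2O[C@H]2C1
F2 | step 4 | (1S,4R)-1-(oct-2-yn-1-yl)cyclopent-2-ene-1,4-diol (hydroxyls cis) | CCCCCC#CC[C@@]1(O)C=C[C@H](O)C1
F3 | step 5 | (4S)-4-hydroxy-4-(oct-2-yn-1-yl)-6-oxabicyclo[3.1.0]hexan-2-one (epoxide oxygen cis to the hydroxyl) | CCCCCC#CC[C@@]1(O)[C@@H]2O[C@@H]2C(=O)C1
F4 | step 7 | (S)-2-chloro-4-(oct-2-yn-1-yl)-4-[(trimethylsilyl)oxy]cyclopent-2-en-1-one | CCCCCC#CC[C@@]1(O[Si](C)(C)C)C=C(Cl)C(=O)C1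
F5 | step 7 | lithium (S)-2-chloro-4-(oct-2-yn-1-yl)-4-[(trimethylsilyl)oxy]cyclopenta-1,5-dien-1-olate | CCCCCC#CC[C@@]1(O[Si](C)(C)C)C=C(Cl)C([O-])=C1.[Li+]
F6 | step 7 | methyl (7R)-7-[(1R,2S)-4-chloro-2-(oct-2-yn-1-yl)-5-oxo-2-[(trimethylsilyl)oxy]cyclopent-3-en-1-yl]-7-hydroxyhept-5-ynoate | CCCCCC#CC[C@@]1(O[Si](C)(C)C)C=C(Cl)C(=O)[C@@H]1[C@H](C#CCCCC(=O)OC)O
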